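## Retrosynthetic overview

- Target 11 ⇐ 3-ketone 10 (hydride reduction re-sets C3 as 3β) ⇐ exocyclic alkene 9 by the key C17–O bond formation: transpositional allylic C–H acetoxylation, Δ8(17) → 17-OAc-Δ7 (new Pd catalysis).
- 9 ⇐ aldehyde 7 (oxidative esterification) ⇐ dienal 6 by catalyst-controlled iminium transfer hydrogenation, which sets C13 (R).
- 6 ⇐ hydroxy enal 4 (exo-selective dehydration of 8α-OH) ⇐ triol 2 by one-pot double oxidation with 1,3-oxidative transposition (C15–O) ⇐ sclareol 1 by enzymatic C3–H hydroxylation.
- No ring is formed: rings A and B, all 20 skeletal carbons and C5, C9, C10 come intact from sclareol; only C–O and C–H bonds are made.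

Labdane numbering is used: ring A = C1–C5, C10; ring B = C5–C10; C17 on C8; C18/C19 on C4; C20 on C10; side chain C11–C15 on C9 with C16 the methyl on C13. Every compound has 5α-H, 9α-H (side chain β) and 10β-CH3. For E/Z mixtures the alkene geometry is left open in the SMILES.

Assumption: short-lived metal-, boron- or catalyst-bound species (chromate esters, iminium ions, allylpalladium species, boron alkoxides) are treated as mechanism only; metal-free species that form in the flask and react on are numbered.

## Route

Step 1
Reactants: 1 sclareol [(13R)-labd-14-ene-8α,13-diol]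
Product: 2 3β-hydroxysclareol [(13R)-labd-14-ene-3β,8α,13-triol]
Conditions: cytochrome P450 BM3 variant evolved for C3 of sclareolide-type decalins (heme-iron enzyme, E. coli lysate), NADP+ (cat.), phosphite dehydrogenase, Na2HPO3, air, K2HPO4/KH2PO4 buffer pH 8.0, 5% EtOH, 25 °C
Reagents that add atoms: dioxygen, O=O
Why: Enzymatic C–H hydroxylation (hydrogen abstraction by the heme iron-oxo species, then oxygen rebound), precedented for sclareolide and sclareol, in which the pocket presents the equatorial C3–H of ring A to the heme so that oxygen is delivered with retention to give the 3β alcohol; this oxygen stays to the end, although its configuration is re-set in step 7.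

Step 2
Reactants: 2 3β-hydroxysclareol
Product: 4 8α-hydroxy-3-oxolabd-13-en-15-al (13E/13Z mixture), via 3-oxosclareol 3 (not isolated)
Conditions: pyridinium chlorochromate [C5H5NH][CrO3Cl] (5 equiv), 4 Å molecular sieves, CH2Cl2, 23 °C, 16 h; filtered through SiO2 and used at once
Reagents that add atoms: pyridinium chlorochromate, c1cc[nH+]cc1.[O-][Cr](=O)(=O)Cl
Why: Babler–Dauben oxidative 1,3-transposition: hexavalent chromium first oxidizes the secondary 3-OH (giving 3), then the chromate ester of the tertiary allylic 13-OH undergoes a [3,3] shift to the primary allylic chromate, which collapses to the enal, so the C15 oxygen comes from the reagent; the non-allylic tertiary 8α-OH cannot be oxidized and no stereocenter is made (the E/Z ratio is levelled in step 4).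

Step 3
Reactants: 4 8α-hydroxy-3-oxolabd-13-en-15-al
Product: 6 3-oxolabda-8(17),13-dien-15-al (13E/13Z mixture), via 8α-chlorosulfite ester 5 (not isolated)
Conditions: SOCl2 (1.5 equiv), pyridine (6 equiv), CH2Cl2, −78 to −40 °C; AgNO3–SiO2 chromatography
Reagents that add atoms: none
Why: E2 dehydration through the chlorosulfite (Barton's rule): the equatorial 8α leaving group has no anti-periplanar ring hydrogen, only those of the axial C17 methyl, so pyridine removes a methyl hydrogen and the exocyclic Δ8(17) alkene forms preferentially; the C8 stereocenter is erased and none is created.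

Step 4
Reactants: 6 3-oxolabda-8(17),13-dien-15-al
Product: 7 (13R)-3-oxolabd-8(17)-en-15-al
Conditions: morpholinium (R)-3,3′-bis(2,4,6-triisopropylphenyl)-1,1′-binaphthyl-2,2′-diyl phosphate (20 mol%), Hantzsch ester (diethyl 2,6-dimethyl-1,4-dihydropyridine-3,5-dicarboxylate, 1.2 equiv), THF, 50 °C, 24 h
Reagents that add atoms: none
Why: Organocatalytic asymmetric transfer hydrogenation by counteranion-directed iminium catalysis: the 13E and 13Z iminium ions equilibrate through the dienamine and the chiral phosphate ion pair exposes one face of C13 to the dihydropyridine hydride, setting 13R under catalyst control in the sense of citral to (R)-citronellal; the hindered ketone and the unconjugated exocyclic alkene are not touched.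

Step 5
Reactants: 7 (13R)-3-oxolabd-8(17)-en-15-al
Product: 9 methyl (13R)-3-oxolabd-8(17)-en-15-oate, via methyl hemiacetal 8 (not isolated)
Conditions: pyridinium dichromate (C5H5NH)2Cr2O7 (6 equiv), MeOH (10 equiv), DMF, 23 °C, 20 h
Reagents that add atoms: methanol, CO
Why: Oxidative esterification: aldehyde and methanol form hemiacetal 8, whose carbinol C–H is oxidized by hexavalent chromium to the methyl ester; the ketone, the alkene and C13 (β to the carbonyl, not epimerizable) are unaffected.

Step 6
Reactants: 9 methyl (13R)-3-oxolabd-8(17)-en-15-oate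
Product: 10 methyl (13R)-17-acetoxy-3-oxolabd-7-en-15-oate
Conditions: Pd(OAc)2 (10 mol%), 4,5-diazafluoren-9-one (10 mol%), 1,4-benzoquinone (2 equiv), NaOAc (20 mol%), AcOH/1,4-dioxane 1:3, 50 °C
Reagents that add atoms: acetic acid, CC(=O)O
Why: Proposed new method: transpositional allylic C–H acetoxylation of a hindered exocyclic 1,1-disubstituted alkene, in which divalent palladium binds C8=C17 on the open α face (the β face is screened by the axial C10 methyl), its acetate removes the axial, π-aligned H-7α (H-9α is tertiary and flanked by C10 and the side chain) to give the η3-allyl spanning C7–C8–C17, and diazafluorenone/benzoquinone-promoted C–O reductive elimination occurs at the primary terminus C17, leaving a trisubstituted Δ7 alkene too hindered to re-enter while benzoquinone returns zerovalent palladium to the divalent state; the closest known reactions are the Pd(OAc)2/benzoquinone and Pd(OAc)2/4,5-diazafluorenone linear allylic acetoxylations of terminal alkenes and of simple methylenecycloalkanes (β-pinene to myrtenyl acetate), not yet shown on a polycyclic Δ8(17) terpenoid where site (C7 versus C9) and terminus (C17 versus C7) must both be controlled.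

Step 7
Reactants: 10 methyl (13R)-17-acetoxy-3-oxolabd-7-en-15-oate
Product: 11 methyl (13R)-17-acetoxy-3β-hydroxylabd-7-en-15-oate (target)
Conditions: NaBH4 (1.0 equiv), MeOH/CH2Cl2 1:1, 0 °C, 30 min
Reagents that add atoms: none
Why: Diastereoselective ketone reduction: hydride attacks C3 axially from the α face, away from the axial 4β-methyl, giving the equatorial 3β alcohol (3S) as in other 3-oxo-4,4-dimethyl terpenoids, while the methyl ester and the allylic acetate survive the short, cold exposure.

## Compound list

1 | sclareol, (13R)-labd-14-ene-8α,13-diol | C=C[C@](C)(O)CC[C@H]1[C@](C)(O)CC[C@H]2C(C)(C)CCC[C@]12C | starting material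
2 | 3β-hydroxysclareol, (13R)-labd-14-ene-3β,8α,13-triol | C=C[C@](C)(O)CC[C@H]1[C@](C)(O)CC[C@H]2C(C)(C)[C@@H](O)CC[C@]12C | intermediate
3 | 3-oxosclareol, (13R)-8α,13-dihydroxylabd-14-en-3-one (not isolated) | C=C[C@](C)(O)CC[C@H]1[C@](C)(O)CC[C@H]2C(C)(C)C(=O)CC[C@]12C | intermediate
4 | 8α-hydroxy-3-oxolabd-13-en-15-al (13E/13Z mixture, E major) | O=CC=C(C)CC[C@H]1[C@](C)(O)CC[C@H]2C(C)(C)C(=O)CC[C@]12C | intermediate
5 | 8α-chlorosulfite ester of 4 (not isolated) | O=CC=C(C)CC[C@H]1[C@](C)(OS(=O)Cl)CC[C@H]2C(C)(C)C(=O)CC[C@]12C | intermediate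
6 | 3-oxolabda-8(17),13-dien-15-al (13E/13Z mixture) | O=CC=C(C)CC[C@H]1C(=C)CC[C@H]2C(C)(C)C(=O)CC[C@]12C | intermediate
7 | (13R)-3-oxolabd-8(17)-en-15-al | O=CC[C@H](C)CC[C@H]1C(=C)CC[C@H]2C(C)(C)C(=O)CC[C@]12C | intermediate
8 | methyl hemiacetal of 7 at C15, both C15 epimers (not isolated) | COC(O)C[C@H](C)CC[C@H]1C(=C)CC[C@H]2C(C)(C)C(=O)CC[C@]12C | intermediate
9 | methyl (13R)-3-oxolabd-8(17)-en-15-oate | COC(=O)C[C@H](C)CC[C@H]1C(=C)CC[C@H]2C(C)(C)C(=O)CC[C@]12C | intermediate
10 | methyl (13R)-17-acetoxy-3-oxolabd-7-en-15-oate | COC(=O)C[C@H](C)CC[C@H]1C(COC(C)=O)=CC[C@H]2C(C)(C)C(=O)CC[C@]12C | intermediate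
11 | methyl (13R)-17-acetoxy-3β-hydroxylabd-7-en-15-oate, (3S,5R,9R,10R,13R) | COC(=O)C[C@H](C)CC[C@H]1C(COC(C)=O)=CC[C@H]2C(C)(C)[C@@H](O)CC[C@]12C | target

## Step count and risks

Total steps: 7. Longest linear sequence: 7 (fully linear from sclareol).

The three steps most likely to fail:

**Step 6 (proposed new method).** The risks are C–H cleavage at C9 instead of C7, acetate delivery to C7, or dehydrogenation of the 3-ketone by palladium. The fallback uses known chemistry, sets out from 9 and returns at 10. Dye-sensitized photooxygenation (O2, tetraphenylporphyrin, visible light, CH2Cl2, 0 °C) is a Schenck ene reaction in which singlet oxygen bonds to C17 on the α face and takes the axial H-7α, giving methyl (13R)-17-hydroperoxy-3-oxolabd-7-en-15-oate F1. PPh3 added to the same flask reduces it to methyl (13R)-17-hydroxy-3-oxolabd-7-en-15-oate F2. Ac2O, pyridine and DMAP at 0 °C then give 10. This costs two extra operations.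

**Step 3.** The risk is poor exo selectivity, with the Δ7 and Δ8 alkene isomers forming. The fallback sets out from 4 and returns at 10; it switches to the endocyclic alkene and oxidizes the C17 methyl directly. Acid-mediated E1 (Zaitsev) dehydration of 4 (cat. p-TsOH, toluene, 40 °C, stopped before the tetrasubstituted isomer builds up) gives 3-oxolabda-7,13-dien-15-al F3; any Δ7 by-product separated from 6 on AgNO3–SiO2 joins here. The conditions of step 4 give (13R)-3-oxolabd-7-en-15-al F4. The conditions of step 5 give, via the methyl hemiacetal of F4 F5, methyl (13R)-3-oxolabd-7-en-15-oate F6. SeO2 (0.5 equiv) with t-BuOOH in CH2Cl2 at 23 °C hydroxylates the C17 methyl by the ene/[2,3] sequence at the more substituted alkene carbon (C9–H is tertiary and hindered), as in the C12 oxidation of drimenyl acetate, giving methyl (13R)-17-hydroxy-3-oxolabd-7-en-15-oate F2. Ac2O/pyridine gives 10.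

**Step 2.** The risk is acid-induced ionization at C13 under pyridinium chlorochromate with capture by the 8α-OH (8,13-ether of the manoyl oxide type). The fallback sets out from 2 and returns at 4; it separates the allylic shift from the oxidation and masks the 8-oxygen. AcCl with N,N-dimethylaniline in CH2Cl2 gives (13R)-labd-14-ene-3β,8α,13-triyl triacetate F7. PdCl2(MeCN)2 (5 mol%) in THF at 23 °C effects the divalent-palladium-catalysed [3,3] shift of the tertiary allylic acetate to labd-13-ene-3β,8α,15-triyl triacetate F8 (13E major; the geometry does not matter for step 4). LiAlH4 in THF at 0 °C gives labd-13-ene-3β,8α,15-triol F9. Dess–Martin periodinane (2.5 equiv, NaHCO3, CH2Cl2) oxidizes the 3-OH and the allylic 15-OH and leaves the tertiary 8-OH, giving 4. This costs three extra operations.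

## Further compounds

F1 | step 6 | methyl (13R)-17-hydroperoxy-3-oxolabd-7-en-15-oate | COC(=O)C[C@H](C)CC[C@H]1C(COO)=CC[C@H]2C(C)(C)C(=O)CC[C@]12C
F2 | step 6 | methyl (13R)-17-hydroxy-3-oxolabd-7-en-15-oate | COC(=O)C[C@H](C)CC[C@H]1C(CO)=CC[C@H]2C(C)(C)C(=O)CC[C@]12C
F3 | step 3 | 3-oxolabda-7,13-dien-15-al (13E/13Z mixture) | O=CC=C(C)CC[C@H]1C(C)=CC[C@H]2C(C)(C)C(=O)CC[C@]12C
F4 | step 3 | (13R)-3-oxolabd-7-en-15-al | O=CC[C@H](C)CC[C@H]1C(C)=CC[C@H]2C(C)(C)C(=O)CC[C@]12C
F5 | step 3 | methyl hemiacetal of F4 at C15 (not isolated) | COC(O)C[C@H](C)CC[C@H]1C(C)=CC[C@H]2C(C)(C)C(=O)CC[C@]12C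
F6 | step 3 | methyl (13R)-3-oxolabd-7-en-15-oate | COC(=O)C[C@H](C)CC[C@H]1C(C)=CC[C@H]2C(C)(C)C(=O)CC[C@]12C
F7 | step 2 | (13R)-labd-14-ene-3β,8α,13-triyl triacetate | C=C[C@](C)(OC(C)=O)CC[C@H]1[C@](C)(OC(C)=O)CC[C@H]2C(C)(C)[C@@H](OC(C)=O)CC[C@]12C
F8 | step 2 | labd-13-ene-3β,8α,15-triyl triacetate (13E major) | CC(=O)OCC=C(C)CC[C@H]1[C@](C)(OC(C)=O)CC[C@H]2C(C)(C)[C@@H](OC(C)=O)CC[C@]12C
F9 | step 2 | labd-13-ene-3β,8α,15-triol (13E major) | OCC=C(C)CC[C@H]1[C@](C)(O)CC[C@H]2C(C)(C)[C@@H](O)CC[C@]12C
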